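All constants were chosen freely; what happens was integrated by code.

Follow the L.

L 0.30 M; time 1.0 h

    D ⇌ Q (K1 = 30, k1 = 0.017 s⁻¹)
    2 L → L2 (k2 = 0.0056 M⁻¹ s⁻¹)
    L ⇌ D (K3 = 1.3, k3 = 0.0063 s⁻¹)

- why nothing more happens at 1.0 h, or that something still does (forward and back rates have come level / it is still moving)
- how much D there is at 1.0 h, in percent of the L charged

- percent here means L units held: one L2 counts as two
- where a step has two of a species, its rate is k times that concentration squared, and two are used at each turn
- the reaction counts as stopped when no species that holds the L changes by six tenths of a point or more over the second half of the time
- run time (flask): 1.0 h

I carry one rule. L, D and Q form a pool joined by reversible steps, and pairing to L2 is the one way out of it. So I take D's balanced share of the pool as the large thing and compute the pairing loss as a correction.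

In the first instants the flask holds L, and the step to D uses it 1.9 times as fast as the pairing does, counting that step's forward rate. The pairing is slower, but it is not small enough to drop.

In the middle, D passes on to Q faster than it returns to L, so I treat D as a steady-state intermediate. L then drains at a net first-order constant a, the forward constant of the step to D times the fraction of D that goes on to Q, 0.00490 s⁻¹. With b twice the pairing constant and c the charge, integrating over the fall of L gives the loss as c minus (a/b) ln(1 + bc/a). That is a share s of the charge, 23.8%. I neglect the return from Q here.

At the end, the relaxation half-lives of 1.04 min and 0.658 min are short against the hour, so L, D and Q stand as 1 to 1.3 to 39.0. This gives f, the balanced share of D in the pool, 3.15%. L then stands at 0.00553 M, and pairing at that level takes 0.206% of the charge over the second half-hour, inside the stop rule given above. I reckon the flask stopped.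

| My reckoning | Value |
|---|---|
| f | 3.15% |
| s | 23.8% |
| D, f times what s leaves | 2.40% |

The forecast puts D at 2.4% and answers "forward and back rates have come level", starting from “The only irreversible leak is dimerisation”.

The flask gives 2.40% of D at 1.00 h and the answer "forward and back rates have come level", and the largest move over the second half is 0.18 percentage points. Left until 40 min, the neighbour flask holds 23.5% as L2, so f of the rest is 2.41%, and that neighbour flask reads 2.40%. The first flask, left until 10.0 h, holds 27.1% as L2, so f of the rest is 2.30%, and it reads 2.29%.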